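I counted half-lives.

| flask | starting material | second substrate | partner | free catalyst | temperature | remark | time |
|---|---|---|---|---|---|---|---|
| alpha | 0.070 M | 1 equiv | 1 equiv | 10 mol% | 4 °C | run made earlier |  |
| zeta | 0.11 M | 1 equiv | 1 equiv | 10 mol% | 12 °C | run made earlier |  |
| midnight | 0.050 M | 1.00 equiv | 1.00 equiv | 10 mol% | 0 °C |  | 15 h |
| winter | 0.050 M | 1.00 equiv | 1.00 equiv | 10 mol% | 15 °C |  | 15 h |

| run | time / h | over-reaction product / % | target / % | catalyst intermediate A / % | starting material / % |
|---|---|---|---|---|---|
| alpha | 2.50 | 3.0 | 31.5 | 0.6 | 64.1 |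
| alpha | 5.00 | 3.9 | 38.6 | 0 | 55.4 |
| alpha | 8.00 | 3.6 | 35.7 | 1.0 | 60.6 |
| alpha | 10.0 | 4.4 | 37.4 | 0.8 | 56.5 |
| alpha | 12.0 | 3.4 | 36.8 | 3.4 | 59.4 |
| zeta | 0.500 | 2.0 | 26.2 | 1.0 | 69.8 |
| zeta | 1.00 | 5.0 | 37.3 | 1.1 | 60.6 |
| zeta | 1.50 | 4.0 | 37.7 | 1.3 | 55.5 |
| zeta | 3.00 | 4.4 | 39.2 | 2.5 | 56.2 |
| zeta | 6.00 | 4.0 | 38.0 | 0.1 | 55.9 |

(readings scatter by 1 percentage point)

1. which of these there is most of at the end, counted by the starting material in it, midnight (starting material / over-reaction product / catalyst intermediate A / target)
2. which of these there is most of at the end, counted by the starting material in it, winter (starting material / over-reaction product / catalyst intermediate A / target)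
3. how much there is at the end of the one of these that leads, in percent of the starting material charged: midnight
4. how much there is at the end of the one of these that leads, in percent of the starting material charged: winter

- the numbers in the tables scatter by 1 percentage point (one standard deviation)

In both runs the target rose to a level and stayed there, so I took its last reading as that level. I called τ the half-life of approach, the time in which the gap to the level halves. The first reading gave τ = 0.894 h in alpha and 0.296 h in zeta. I assumed the rate follows concentration and gave the rest of that difference, a factor 1.92, to temperature. That made τ 1.73 h in midnight and 0.510 h in winter.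

The count N, the time divided by τ, came to 8.65 for midnight and 29.4 for winter. Because τ is short against 15 h, I expected both end readings to be plateau readings, with 0.249% of the gap left in midnight. My count gave no height for the plateau.

The forecast put starting material ahead in both flasks, at 58.5% in midnight and 56% in winter, holding that the “plateau hardly changes with concentration or temperature”.

The flasks gave starting material at 59.2% in midnight and starting material at 65.5% in winter.

    partner + catalyst intermediate B → free catalyst + second product (k = 43.5 M⁻¹ h⁻¹, Ea = 63.0 kJ mol⁻¹)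
    second substrate + free catalyst ⇌ catalyst intermediate B (K = 73.0 M⁻¹, k = 31.8 M⁻¹ h⁻¹, Ea = 61.0 kJ mol⁻¹, ΔH = 43.0 kJ mol⁻¹)
    partner + target → over-reaction product (k = 1.45 M⁻¹ h⁻¹, Ea = 67.0 kJ mol⁻¹)
    starting material + free catalyst ⇌ catalyst intermediate A (K = 15.0 M⁻¹, k = 36.8 M⁻¹ h⁻¹, Ea = 66.0 kJ mol⁻¹, ΔH = 26.0 kJ mol⁻¹)
    partner → decomposed reagent (k = 0.122 h⁻¹, Ea = 87.0 kJ mol⁻¹)
    partner + catalyst intermediate A → free catalyst + target (k = 615 M⁻¹ h⁻¹, Ea = 60.0 kJ mol⁻¹)
    (constants at 0 °C)

Winter already stood at 65.5% starting material after 7.50 h, and ten times the time changed nothing. In winter the partner, the limiting reagent, stood at 0% of its charge, against 66% for the starting material. A neighbour of winter took 40 mol% of free catalyst. If the rate follows the catalyst, its count is 118, so I read its end as a stop too. There the starting material fell to 41.5% and the target led with 53.1%.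

All runs come from a simulation from invented constants; the scatter is artificial.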